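Has this flask stopped by 2.5 h, and how much of each hand has become product?

left-handed substrate 1.0 M; partner 3.00 M; right-handed substrate 1.0 M; time 2.5 h

    partner + left-handed substrate → left-handed product (k1 = 1.83 × 10⁻⁴ /M/s)
    partner + right-handed substrate → right-handed product (k2 = 6.01 × 10⁻⁵ /M/s)

- partner is single-handed; left-handed substrate and right-handed substrate are mirror images of each other, charged as a racemate, each of them at the stated concentration
- the reaction counts as stopped when no species that holds the left-handed substrate and right-handed substrate together changes by six tenths of a point or more over the second half of the time
- run time (flask): 2.5 h
- the handed part of partner does not stay in what it makes, so the products of the two hands are mirror images too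

1. at 2.5 h, what has stopped the reaction, if anything has (it is still moving / the partner has run out first / all of the left-handed substrate has reacted)
2. how much of the left-handed substrate and right-handed substrate together has reacted by 2.5 h
3. how much left-handed product there is at 2.5 h, in percent of the left-handed substrate and right-handed substrate together charged
4. how much right-handed product there is at 2.5 h, in percent of the left-handed substrate and right-handed substrate together charged

I count turnovers. A hand's turnover count is its starting rate, as a fraction of its own charge, multiplied by the run time: 4.94 lifetimes for the left-handed substrate, 1.62 for the right-handed. The left count over the right count is the selectivity factor 3.04. Both hands meet the same partner at each moment, so the lifetimes they really pass keep that ratio, whatever the partner does.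

Two things slow the rates. Each hand's own loss cuts its rate by a factor e per lifetime passed. The partner's falling share cuts both rates alike. The partner charge exceeds the two substrate charges together, so that share has a floor of 33.3%.

I take the mean share midway between full charge and floor, 0.667. That leaves 3.29 lifetimes for the left hand and 1.08 for the right. On this estimate 3.71% of the left-handed charge remains and 33.9% of the right-handed. I reckon 81.2% reacted, 48.1% left-handed product and 33.1% right-handed product, and with the right hand 1.08 lifetimes in, I call the flask still moving.

The forecast says it is still moving, with 79.3% reacted, 47.6% left-handed product and 31.7% right-handed product, citing “roughly the threefold rate ratio acting on a shared partner”. My conversion stands 1.9 percentage points above it.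

The simulation gives this for the flask: it is still moving, with 79.3% reacted, 47.6% left-handed product and 31.7% right-handed product. Its left-handed product moves 5 points when the partner charge is lowered to 2.08 M. In this flask, 37% of the right-handed charge remains, which is 0.99 lifetimes; multiplied by 3.04, that leaves 4.70% of the left-handed charge, and the reading is 4.7%. In the neighbour flask with 0.75 M of partner, 83% of the right-handed charge remains, so the same step gives 56.8%, and that flask reads 57% of the left-handed charge.

(All constants were set for the occasion; what happens was integrated by code.)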